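The synthesis rests on disconnecting ring A between the carbinol carbon C3 and the ring-alkene carbon C2 (eremophilane numbering). An intramolecular Nozaki–Hiyama–Kishi reaction closes ring A onto a finished ring B: a (Z)-iodovinyl group on C10 of a 6-isopropylidene cyclohexenone adds to a side-chain aldehyde, forming the C2–C3 bond, the C3 carbinol and the 1,9-dien-8-one chromophore in one operation. The step exploits the allylic C3–O carbon flanked by the cis C1=C2 alkene of the cyclohexene ring A. The precursor carries the C4/C5 methyl stereocentres from one iridium-catalysed allylic alkylation; C3 is afterwards fixed by oxidation and face-selective reduction, then acylated.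

Key step: step 8

Numbering note: eremophilane locants are used in the text. Ring A is C1–C5 plus C10 and ring B is C5–C10. C3 bears the ester oxygen, C4 and C5 bear the methyls C15 and C14, C7 bears the isopropylidene and C8 is the ketone.

Assumption: in step 2 the phosphoramidite antipode is taken to be the one that delivers the (S)-configured allylic carbon; its absolute sense has to be assigned on the first run.

Step 1
Reactants: 1 3-ethoxycyclohex-2-en-1-one
Product: 2 rac-3-ethoxy-6-methylcyclohex-2-en-1-one
Conditions: LiN(iPr)2, THF, −78 °C; MeI, −78 → 0 °C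
Reagents that add atoms: iodomethane, CI
Why: Kinetic α'-deprotonation of the vinylogous ester and SN2 methylation (Stork–Danheiser alkylation) should give 2; its new stereocenter is racemic and is erased by enolisation in step 2.

Step 2
Reactants: 2 rac-3-ethoxy-6-methylcyclohex-2-en-1-one; 3 (E)-1-chlorobut-2-ene
Product: 4 (R)-6-[(S)-but-3-en-2-yl]-3-ethoxy-6-methylcyclohex-2-en-1-one
Conditions: Ba[N(SiMe3)2]2 (0.55 equiv), THF, −78 °C; then 3, [Ir(cod)Cl]2 (2 mol%), O,O'-(1,1'-binaphthalene-2,2'-diyl) N,N-bis(1-phenylethyl)phosphoramidite (4 mol%), −78 → 25 °C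
Reagents that add atoms: none
Why: Iridium-catalysed branched-selective asymmetric allylic alkylation: the barium enolate attacks the methyl-bearing terminus of the Ir π-crotyl complex anti to the metal, so the ligand fixes the allylic stereocenter C4 and the same outer-sphere event selects the enolate face that sets quaternary C5, as in known constructions of adjacent quaternary and tertiary centres from cyclic α-methyl ketone enolates.

Step 3
Reactants: 4 (R)-6-[(S)-but-3-en-2-yl]-3-ethoxy-6-methylcyclohex-2-en-1-one; 5 ethynyltrimethylsilane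
Product: 7 (R)-4-[(S)-but-3-en-2-yl]-4-methyl-3-[(trimethylsilyl)ethynyl]cyclohex-2-en-1-one, via propargylic alkoxide adduct 6 (not isolated)
Conditions: 5, n-BuLi, THF, −78 °C; anhydrous CeCl3; then 4, −78 → 0 °C; then 1 M HCl, THF, 25 °C
Reagents that add atoms: water, O
Why: Stork–Danheiser transposition: 1,2-addition of the acetylide to the hindered vinylogous-ester carbonyl, then acid-induced loss of water and hydrolysis of the enol ether moves the carbonyl to C8 and leaves the alkyne on the now sp2 C10; no stereocenter is formed or touched.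

Step 4
Reactants: 7 (R)-4-[(S)-but-3-en-2-yl]-4-methyl-3-[(trimethylsilyl)ethynyl]cyclohex-2-en-1-one; 8 acetone
Product: 11 (R)-4-[(S)-but-3-en-2-yl]-4-methyl-6-(propan-2-ylidene)-3-[(trimethylsilyl)ethynyl]cyclohex-2-en-1-one, via aldolate 9 (not isolated), via mesylate 10 (not isolated)
Conditions: LiN(iPr)2, THF, −78 °C; acetone; MsCl, −78 → 0 °C; DBU, 25 °C
Reagents that add atoms: none
Why: Kinetic enolisation at C7 (the only enolisable position), aldol addition to acetone, in situ sulfonylation and E1cB elimination should give the conjugated tetrasubstituted isopropylidene (aldol condensation); no stereocenter is created.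

Step 5
Reactants: 11 (R)-4-[(S)-but-3-en-2-yl]-4-methyl-6-(propan-2-ylidene)-3-[(trimethylsilyl)ethynyl]cyclohex-2-en-1-one
Product: 12 (R)-4-[(S)-but-3-en-2-yl]-3-(iodoethynyl)-4-methyl-6-(propan-2-ylidene)cyclohex-2-en-1-one
Conditions: N-iodosuccinimide, AgNO3 (10 mol%), DMF, 25 °C, dark
Reagents that add atoms: N-iodosuccinimide, O=C1CCC(=O)N1I
Why: Silver-catalysed iododesilylation of the alkynylsilane (via a silver acetylide) is selective for the C–Si bond and leaves the alkenes untouched; no stereocenter is involved.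

Step 6
Reactants: 12 (R)-4-[(S)-but-3-en-2-yl]-3-(iodoethynyl)-4-methyl-6-(propan-2-ylidene)cyclohex-2-en-1-one
Product: 14 (R)-2-[(R)-2-(iodoethynyl)-1-methyl-4-oxo-5-(propan-2-ylidene)cyclohex-2-en-1-yl]propanal, via vicinal diol 13 (not isolated)
Conditions: OsO4 (2 mol%), NaIO4 (4 equiv), 2,6-lutidine, 1,4-dioxane/H2O 3:1, 25 °C
Reagents that add atoms: sodium periodate, [Na+].[O-]I(=O)(=O)=O (oxygen relayed through osmium tetroxide, O=[Os](=O)(=O)=O)
Why: Lemieux–Johnson oxidative cleavage: osmylation selects the electron-rich monosubstituted vinyl group over the electron-poor enone, the tetrasubstituted alkylidene and the iodoalkyne, and the lutidine buffer keeps the α-stereocenter C4 intact.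

Step 7
Reactants: 14 (R)-2-[(R)-2-(iodoethynyl)-1-methyl-4-oxo-5-(propan-2-ylidene)cyclohex-2-en-1-yl]propanal
Product: 15 (R)-2-[(R)-2-[(Z)-2-iodoethenyl]-1-methyl-4-oxo-5-(propan-2-ylidene)cyclohex-2-en-1-yl]propanal
Conditions: KO2CN=NCO2K, AcOH, pyridine, 1,4-dioxane/i-PrOH, 0 → 25 °C
Reagents that add atoms: none
Why: Diimide reduction delivers both hydrogens suprafacially to the iodoalkyne, so the (Z)-iodoalkene needed for an endocyclic ring alkene should result; carbonyls and the tri- and tetrasubstituted conjugated alkenes react far more slowly.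

Step 8
Reactants: 15 (R)-2-[(R)-2-[(Z)-2-iodoethenyl]-1-methyl-4-oxo-5-(propan-2-ylidene)cyclohex-2-en-1-yl]propanal
Product: 17 (4aR,5R,6R)-6-hydroxy-4a,5-dimethyl-3-(propan-2-ylidene)-4,4a,5,6-tetrahydronaphthalen-2(3H)-one, via alkenylchromium dichloride 16 (not isolated)
Conditions: CrCl2 (6 equiv), NiCl2 (2 mol%), degassed DMSO, 25 °C, 0.005 M, slow addition
Reagents that add atoms: none
Why: Divalent chromium reduces NiCl2 to zerovalent nickel, which inserts into the alkenyl C–I bond with retention; transmetalation gives the (Z)-alkenyl trivalent-chromium species 16, whose C2 adds to the chromium-bound aldehyde carbon C3 (intramolecular Nozaki–Hiyama–Kishi reaction, the closest known type being alkenyl iodide/aldehyde cyclisations to 2-cycloalkenols). Ring A is closed as a six-membered carbocycle by 6-exo-trig attack on the C=O, the C1=C2 alkene ending endocyclic, which is why the Z-iodide is mandatory. The new stereocenter C3 is controlled by the adjacent C4 stereocenter and the pseudoaxial C14 methyl: a transition state with the aldehyde hydrogen between C5 and C15 and the O–Cr group pseudoequatorial, away from C14, should favour the 3R carbinol (C6 R in the naphthalenone name). This sense is not required, because step 9 converts both C3 epimers into the same enedione. The step needs chemoselectivity for the aldehyde over the cross-conjugated C8 ketone and the dienone acceptor, secured by the aldehyde selectivity of organochromium reagents, and cyclisation over oligomerisation, secured by high dilution and the cis disposition of C2 and the side chain across the diene. Epimerisation at C4 should be avoided by the neutral aprotic medium.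

Step 9
Reactants: 17 (4aR,5R,6R)-6-hydroxy-4a,5-dimethyl-3-(propan-2-ylidene)-4,4a,5,6-tetrahydronaphthalen-2(3H)-one
Product: 18 (4aR,5R)-4a,5-dimethyl-3-(propan-2-ylidene)-4,4a-dihydronaphthalene-2,6(3H,5H)-dione
Conditions: Dess–Martin periodinane, NaHCO3, CH2Cl2, 0 → 25 °C
Reagents that add atoms: none
Why: Dess–Martin oxidation of the allylic alcohol removes the C3 stereocenter and converges both epimers of 17 to one enedione under buffered conditions that should not epimerise C4.

Step 10
Reactants: 18 (4aR,5R)-4a,5-dimethyl-3-(propan-2-ylidene)-4,4a-dihydronaphthalene-2,6(3H,5H)-dione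
Product: 19 (4aR,5R,6S)-6-hydroxy-4a,5-dimethyl-3-(propan-2-ylidene)-4,4a,5,6-tetrahydronaphthalen-2(3H)-one
Conditions: NaBH4 (1.0 equiv), CeCl3·7H2O, MeOH/CH2Cl2, −78 °C
Reagents that add atoms: none
Why: Luche 1,2-reduction: the ring A enone carbonyl is more accessible and more electrophilic than the doubly cross-conjugated C8 carbonyl flanked by the isopropylidene, and hydride should add anti to the pseudoaxial angular methyl C14 (1,3 to C3), setting the pseudoaxial 3S alcohol cis to both methyls (steric approach control).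

Step 11
Reactants: 20 (S)-2-methylbutan-1-ol
Product: 21 (S)-2-methylbutanal
Conditions: TEMPO (10 mol%), PhI(OAc)2, CH2Cl2, 0 → 25 °C; used at once as a solution
Reagents that add atoms: none
Why: TEMPO/iodosobenzene diacetate oxidation (oxoammonium mechanism) is non-basic, so the α-stereocenter of the aldehyde should be retained.

Step 12
Reactants: 21 (S)-2-methylbutanal; 22 triethyl (E)-4-phosphonocrotonate
Product: 23 ethyl (2E,4E,6S)-6-methylocta-2,4-dienoate
Conditions: 22, LiN(SiMe3)2, THF, −78 °C; then 21, −78 → 0 °C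
Reagents that add atoms: none
Why: Vinylogous Horner–Wadsworth–Emmons olefination should form the new C4=C5 bond E-selectively and keep the E-geometry of the phosphonate; addition at −78 °C avoids epimerisation of the α-branched aldehyde.

Step 13
Reactants: 23 ethyl (2E,4E,6S)-6-methylocta-2,4-dienoate
Product: 24 (2E,4E,6S)-6-methylocta-2,4-dienoic acid
Conditions: LiOH, THF/MeOH/H2O, 25 °C; then 1 M HCl
Reagents that add atoms: lithium hydroxide, [Li+].[OH-]
Why: Saponification of the ethyl ester; the remote stereocenter and the diene geometry are not affected.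

Step 14
Reactants: 19 (4aR,5R,6S)-6-hydroxy-4a,5-dimethyl-3-(propan-2-ylidene)-4,4a,5,6-tetrahydronaphthalen-2(3H)-one; 24 (2E,4E,6S)-6-methylocta-2,4-dienoic acid
Product: 26 (4aR,5R,6S)-4a,5-dimethyl-2-oxo-3-(propan-2-ylidene)-2,3,4,4a,5,6-hexahydronaphthalen-6-yl (2E,4E,6S)-6-methylocta-2,4-dienoate (CNP0215744.1), via mixed anhydride 25 (not isolated)
Conditions: 24, 2,4,6-trichlorobenzoyl chloride, Et3N, THF, 25 °C; then 19, DMAP, toluene, 40 °C
Reagents that add atoms: none
Why: Yamaguchi esterification: the acid is activated as mixed anhydride 25 and transferred by DMAP to the hindered pseudoaxial alcohol with retention at C3, since the C3–O bond is not broken.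

Compound list
1 | 3-ethoxycyclohex-2-en-1-one | CCOC1=CC(=O)CCC1 | starting material
2 | rac-3-ethoxy-6-methylcyclohex-2-en-1-one | CCOC1=CC(=O)C(C)CC1 | intermediate
3 | (E)-1-chlorobut-2-ene | C/C=C/CCl | starting material
4 | (R)-6-[(S)-but-3-en-2-yl]-3-ethoxy-6-methylcyclohex-2-en-1-one | C=C[C@H](C)[C@@]1(C)CCC(OCC)=CC1=O | intermediate
5 | ethynyltrimethylsilane | C#C[Si](C)(C)C | starting material
6 | (6R)-6-[(S)-but-3-en-2-yl]-3-ethoxy-6-methyl-1-[(trimethylsilyl)ethynyl]cyclohex-2-en-1-ol, present as its metal alkoxide, C1 epimers | C=C[C@H](C)[C@@]1(C)CCC(OCC)=CC1(O)C#C[Si](C)(C)C | intermediate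
7 | (R)-4-[(S)-but-3-en-2-yl]-4-methyl-3-[(trimethylsilyl)ethynyl]cyclohex-2-en-1-one | C=C[C@H](C)[C@@]1(C)CCC(=O)C=C1C#C[Si](C)(C)C | intermediate
8 | acetone | CC(C)=O | starting material
9 | (4R)-4-[(S)-but-3-en-2-yl]-6-(2-hydroxypropan-2-yl)-4-methyl-3-[(trimethylsilyl)ethynyl]cyclohex-2-en-1-one, present as its lithium alkoxide, C6 epimers | C=C[C@H](C)[C@@]1(C)CC(C(C)(C)O)C(=O)C=C1C#C[Si](C)(C)C | intermediate
10 | methanesulfonate of 9 | C=C[C@H](C)[C@@]1(C)CC(C(C)(C)OS(C)(=O)=O)C(=O)C=C1C#C[Si](C)(C)C | intermediate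
11 | (R)-4-[(S)-but-3-en-2-yl]-4-methyl-6-(propan-2-ylidene)-3-[(trimethylsilyl)ethynyl]cyclohex-2-en-1-one | C=C[C@H](C)[C@@]1(C)CC(=C(C)C)C(=O)C=C1C#C[Si](C)(C)C | intermediate
12 | (R)-4-[(S)-but-3-en-2-yl]-3-(iodoethynyl)-4-methyl-6-(propan-2-ylidene)cyclohex-2-en-1-one | C=C[C@H](C)[C@@]1(C)CC(=C(C)C)C(=O)C=C1C#CI | intermediate
13 | (4R)-4-[(2R)-3,4-dihydroxybutan-2-yl]-3-(iodoethynyl)-4-methyl-6-(propan-2-ylidene)cyclohex-2-en-1-one, carbinol epimers | OCC(O)[C@H](C)[C@@]1(C)CC(=C(C)C)C(=O)C=C1C#CI | intermediate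
14 | (R)-2-[(R)-2-(iodoethynyl)-1-methyl-4-oxo-5-(propan-2-ylidene)cyclohex-2-en-1-yl]propanal | O=C[C@H](C)[C@@]1(C)CC(=C(C)C)C(=O)C=C1C#CI | intermediate
15 | (R)-2-[(R)-2-[(Z)-2-iodoethenyl]-1-methyl-4-oxo-5-(propan-2-ylidene)cyclohex-2-en-1-yl]propanal | O=C[C@H](C)[C@@]1(C)CC(=C(C)C)C(=O)C=C1/C=C\I | intermediate
16 | (Z)-alkenylchromium dichloride from 15, chromium on C2 | O=C[C@H](C)[C@@]1(C)CC(=C(C)C)C(=O)C=C1/C=C\[Cr](Cl)Cl | intermediate
17 | (4aR,5R,6R)-6-hydroxy-4a,5-dimethyl-3-(propan-2-ylidene)-4,4a,5,6-tetrahydronaphthalen-2(3H)-one, expected major C6 epimer, carried on together with the 6S epimer | O[C@@H]1C=CC2=CC(=O)C(=C(C)C)C[C@]2(C)[C@H]1C | intermediate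
18 | (4aR,5R)-4a,5-dimethyl-3-(propan-2-ylidene)-4,4a-dihydronaphthalene-2,6(3H,5H)-dione | O=C1C=CC2=CC(=O)C(=C(C)C)C[C@]2(C)[C@H]1C | intermediate
19 | (4aR,5R,6S)-6-hydroxy-4a,5-dimethyl-3-(propan-2-ylidene)-4,4a,5,6-tetrahydronaphthalen-2(3H)-one | O[C@H]1C=CC2=CC(=O)C(=C(C)C)C[C@]2(C)[C@H]1C | intermediate
20 | (S)-2-methylbutan-1-ol | CC[C@H](C)CO | starting material
21 | (S)-2-methylbutanal | CC[C@H](C)C=O | intermediate
22 | triethyl (E)-4-phosphonocrotonate | CCOC(=O)/C=C/CP(=O)(OCC)OCC | starting material
23 | ethyl (2E,4E,6S)-6-methylocta-2,4-dienoate | CC[C@H](C)/C=C/C=C/C(=O)OCC | intermediate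
24 | (2E,4E,6S)-6-methylocta-2,4-dienoic acid | CC[C@H](C)/C=C/C=C/C(=O)O | intermediate
25 | (2E,4E,6S)-6-methylocta-2,4-dienoic 2,4,6-trichlorobenzoic anhydride | CC[C@H](C)/C=C/C=C/C(=O)OC(=O)c1c(Cl)cc(Cl)cc1Cl | intermediate
26 | (4aR,5R,6S)-4a,5-dimethyl-2-oxo-3-(propan-2-ylidene)-2,3,4,4a,5,6-hexahydronaphthalen-6-yl (2E,4E,6S)-6-methylocta-2,4-dienoate (CNP0215744.1) | CC[C@H](C)/C=C/C=C/C(=O)O[C@H]1C=CC2=CC(=O)C(=C(C)C)C[C@]2(C)[C@H]1C | target

Total step count: 14. Longest linear sequence: 11 steps (steps 1–10 and 14); steps 11–13 make the side-chain acid.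

Steps most likely to fail

1. Step 2. The branched regioselectivity may erode with the small methyl-substituted allyl terminus, or the tetrasubstituted enolate may show poor facial discrimination, so that the C4/C5 pair forms with low diastereoselectivity. The fallback sets out from 2 and comes back at 4. The lithium enolate of 2 (LiN(iPr)2, THF, −78 °C) is allylated under palladium catalysis ([Pd(C3H5)Cl]2 with N,N'-(cyclohexane-1,2-diyl)bis[2-(diphenylphosphino)benzamide], antipode chosen as in the assumption) with racemic methyl (E)-pent-3-en-2-yl carbonate F1, made from commercial (E)-pent-3-en-2-ol with methyl chloroformate and pyridine. The symmetrical 1,3-dimethylallyl palladium intermediate removes the regiochemical question and should give (R)-3-ethoxy-6-methyl-6-[(2S,3E)-pent-3-en-2-yl]cyclohex-2-en-1-one F2. Ethenolysis (ethylene, second-generation Hoveyda–Grubbs catalyst, CH2Cl2) then trims the propenyl group to vinyl and returns to 4.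

2. Step 8. The alkenylchromium may be protonated before it cyclises, the dienone may be degraded by the excess divalent chromium, or intermolecular coupling may compete with ring closure. The fallback sets out from 15 and comes back at 17, closing the same bond catalytically. Stereoretentive borylation (bis(pinacolato)diboron, PdCl2(dppf), KOAc, 1,4-dioxane, 60 °C) should give (R)-2-[(R)-1-methyl-4-oxo-5-(propan-2-ylidene)-2-[(Z)-2-(4,4,5,5-tetramethyl-1,3,2-dioxaborolan-2-yl)ethenyl]cyclohex-2-en-1-yl]propanal F3. Rhodium-catalysed intramolecular 1,2-addition of the alkenylboronate to the aldehyde ([Rh(cod)OH]2, 1,4-dioxane/H2O, 60 °C) should then give 17.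

3. Step 10. The C8 carbonyl may be reduced competitively, or the facial bias at C3 may be insufficient. The fallback sets out from 17 and comes back at 19, bypassing steps 9 and 10 by inverting the NHK carbinol instead of re-forming it. Invertive esterification (PPh3, diisopropyl azodicarboxylate, 4-nitrobenzoic acid, toluene, 0 → 25 °C) should give (4aR,5R,6S)-4a,5-dimethyl-2-oxo-3-(propan-2-ylidene)-2,3,4,4a,5,6-hexahydronaphthalen-6-yl 4-nitrobenzoate F4. Methanolysis (K2CO3, MeOH, 0 °C) then releases 19; any 6S alcohol already present in 17 is 19 itself.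

Further compounds
F1 | step 2 | rac-methyl (E)-pent-3-en-2-yl carbonate | C/C=C/C(C)OC(=O)OC
F2 | step 2 | (R)-3-ethoxy-6-methyl-6-[(2S,3E)-pent-3-en-2-yl]cyclohex-2-en-1-one | C/C=C/[C@H](C)[C@@]1(C)CCC(OCC)=CC1=O
F3 | step 8 | (R)-2-[(R)-1-methyl-4-oxo-5-(propan-2-ylidene)-2-[(Z)-2-(4,4,5,5-tetramethyl-1,3,2-dioxaborolan-2-yl)ethenyl]cyclohex-2-en-1-yl]propanal | O=C[C@H](C)[C@@]1(C)CC(=C(C)C)C(=O)C=C1/C=C\B2OC(C)(C)C(C)(C)O2
F4 | step 10 | (4aR,5R,6S)-4a,5-dimethyl-2-oxo-3-(propan-2-ylidene)-2,3,4,4a,5,6-hexahydronaphthalen-6-yl 4-nitrobenzoate | O=C(O[C@H]1C=CC2=CC(=O)C(=C(C)C)C[C@]2(C)[C@H]1C)c1ccc(cc1)[N+](=O)[O-]
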